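The runs stem from a simulated flask with constants of no real substance; scatter was added.

Product stands higher in the east run than in the south run at 50.0 min, 71.9 % against 59.5 %, and the two runs differ in their charge of precatalyst, so the pairs of readings to watch are those at equal conversion. Both runs start from 0.094 M, so at equal conversion c(starting material) and c(product) are equal too, and the order in starting material drops out of the comparison.

| setting | south | east | south-east | flask |
|---|---|---|---|---|
| starting material | 0.094 M | 0.094 M | 0.14 M | 0.094 M |
| precatalyst | 1.3 µM | 2.1 µM | 0.94 µM | 0.94 µM |
| remark | run made earlier | run made earlier | run made earlier |  |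

| run | time / min | product / % |
|---|---|---|
| south | 20.0 | 32.1 |
| south | 40.0 | 53.6 |
| south | 50.0 | 59.5 |
| south | 80.0 | 72.7 |
| east | 10.0 | 23.9 |
| east | 25.0 | 52.4 |
| east | 50.0 | 71.9 |
| east | 80.0 | 80.9 |
| south-east | 10.0 | 9.2 |
| south-east | 25.0 | 26.6 |
| south-east | 50.0 | 48.7 |
| south-east | 80.0 | 67.7 |

(scatter of a reading: 0.5 percentage points)

- factor on the rate of making product when 50 % of the starting material are converted if precatalyst is charged twice over
- factor on the rate when 50 % of the starting material are converted if precatalyst is charged at 0.10 µM instead

- what may be going on: precatalyst <-> enzyme; starting material + enzyme -> product + enzyme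

How much faster is the east run? It reads 52.4 % at 25.0 min and 71.9 % at 50.0 min, while the south run reads 53.6 % at 40.0 min and 72.7 % at 80.0 min. These pairs differ by 1.2 percentage points and 0.8 points, so they count as matched only roughly, given a scatter of 0.5 points. Both pairs have a time ratio of 1.60, against a charge ratio of 1.62.

What does that make the order in catalyst, the logarithm of the time ratio over the logarithm of the charge ratio at equal conversion? As a reading from these two runs, with their scatter, it is n = 0.980, so doubling the charge should multiply the rate by 1.97.

Does n reach down to 0.10 µM, a charge below that of each run so far? Precatalyst <-> enzyme has one catalyst species on each side, so its equilibrium share should not change with the charge. My reckoning therefore carries n down and gives 0.111.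

The forecast, calling the order “close to linear and perhaps slightly sublinear”, gives 1.9 (1.7 to 2.05) and 0.115 (0.07 to 0.17), so its factor on doubling is lower than mine and its factor at the small charge higher.

The flask gives 2.00 on doubling and 0.106 at 0.10 µM.

    precatalyst ⇌ enzyme (K = 1.05, k = 0.248 /min)
    starting material + enzyme → product + enzyme, rate k2*[starting material]^2.5*[enzyme]/(1 + ([starting material]/Kh2)^2.5) (0.0651 M, k = 63100 /M².5/s)

In the flask, enzyme stands at 50.6 % of the catalyst charged at 0.150 h and at 51.2 % at 15.0 h, with precatalyst at 49.4 % and 48.8 %. The flask reaches 50 % conversion at 0.819 h. Scaled by n, that time becomes 22.3 min for the east run, a little earlier than its reading of 52.4 % at 25.0 min.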